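**Retrosynthetic overview**

1. Numbering is that of the isochromanone (C1 lactone carbonyl, O2, C3, C4, C4a, C5–C8, C8a; ring A = arene, ring B = lactone). The plan rests on ring A being a resorcylate: C1–C8a–C8–C7–C6–C5–C4a is an unbroken 1,3-oxygenated chain, so C8a–C4a is an aldol bond, and C1 with O8 can travel as a 2,2-dimethyl-1,3-dioxin-4-one that later acylates O2.
2. Ring B is cut at C1–O2 (transacylation of the dioxinone after desilylation). Ring A is cut at C8a–C4a (aldol cycloaromatisation of an open-chain diketo-dioxinone).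
3. The diketo-dioxinone is cut at C4a–C5 into the dianion of a keto-dioxinone (C1, C5–C8a) and a β-silyloxy Weinreb amide (C3, C4, C4a and the ketal-protected side chain).
4. C3 is set by (R)-BINAP–ruthenium hydrogenation of a β-keto ester made from 7-oxododecanoic acid (enamine acylation, retro-Claisen ring opening, malonate chain extension).
5. Ring order: ring A (step 10), then ring B (step 12); the side-chain ketone is unmasked last.

Key step: step 10

Remark: RuCl2[(R)-BINAP] is assumed to reduce the β-keto ester of step 4 with the facial sense known for simple 3-oxoalkanoates, which corresponds to (3R) here; 1,3-dicarbonyl compounds are drawn as keto tautomers.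

**Route**

Step 1
Reactants: 1 4-(cyclohex-1-en-1-yl)morpholine; 2 hexanoyl chloride
Product: 4 2-hexanoylcyclohexan-1-one, via acylated enamine 3 (not isolated)
Conditions: Et3N, CHCl3, 35 °C; then 6 M aq. HCl, reflux
Reagents that add atoms: water, O
Why: Stork enamine acylation, in which the nucleophilic β-carbon of the enamine is acylated, Et3N takes up HCl, and aqueous acid hydrolyses the vinylogous amide to the 1,3-diketone.

Step 2
Reactants: 4 2-hexanoylcyclohexan-1-one
Product: 6 7-oxododecanoic acid, via sodium 7-oxododecanoate 5 (not isolated)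
Conditions: NaOH (3 equiv), H2O–EtOH, reflux; then aq. HCl to pH 1, 0 °C
Reagents that add atoms: sodium hydroxide, [Na+].[OH-]
Why: Retro-Claisen cleavage of a 2-acylcyclohexanone, in which hydroxide adds to the more electrophilic ring carbonyl and the ring opens, so that the six ring carbons become C1–C6 of the keto acid.

Step 3
Reactants: 6 7-oxododecanoic acid; 7 magnesium bis(3-ethoxy-3-oxopropanoate)
Product: 9 ethyl 3,9-dioxotetradecanoate, via acyl imidazole 8 (not isolated)
Conditions: CDI, THF, rt; then Mg(O2CCH2CO2Et)2, THF, rt → 40 °C; 1 M aq. HCl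
Reagents that add atoms: none
Why: Masamune-type chain extension (decarboxylative Claisen condensation of a magnesium malonate half-ester with an acyl imidazole), which should give the β-keto ester while the isolated ketone stays inert.

Step 4
Reactants: 9 ethyl 3,9-dioxotetradecanoate
Product: 10 ethyl (3R)-3-hydroxy-9-oxotetradecanoate
Conditions: H2 (10 atm), RuCl2[(R)-BINAP] (0.5 mol%), EtOH, 50 °C
Reagents that add atoms: none
Why: Noyori asymmetric hydrogenation, in which the β-keto ester chelates ruthenium and the (R)-BINAP ligand directs hydride to the face that gives the (3R)-carbinol, while the non-chelating C9 ketone should not be reduced by this diamine-free catalyst.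

Step 5
Reactants: 10 ethyl (3R)-3-hydroxy-9-oxotetradecanoate
Product: 11 ethyl (3R)-3-[(tert-butyldimethylsilyl)oxy]-9-oxotetradecanoate
Conditions: TBSCl, imidazole, DMF, rt
Reagents that add atoms: tert-butyldimethylsilyl chloride, CC(C)(C)[Si](C)(C)Cl
Why: Imidazole-promoted silylation of a secondary alcohol, chosen over a silyl triflate so that the ketone is not converted into a silyl enol ether.

Step 6
Reactants: 11 ethyl (3R)-3-[(tert-butyldimethylsilyl)oxy]-9-oxotetradecanoate
Product: 12 ethyl (3R)-3-[(tert-butyldimethylsilyl)oxy]-8-(2-pentyl-1,3-dioxolan-2-yl)octanoate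
Conditions: Me3SiOCH2CH2OSiMe3, Me3SiOTf (5 mol%), CH2Cl2, −78 → −20 °C; then pyridine
Reagents that add atoms: 1,2-bis(trimethylsilyloxy)ethane, C[Si](C)(C)OCCO[Si](C)(C)C
Why: Noyori ketalisation, an aprotic low-temperature dioxolane formation driven by release of hexamethyldisiloxane, which the silyl ether and the ester should tolerate.

Step 7
Reactants: 12 ethyl (3R)-3-[(tert-butyldimethylsilyl)oxy]-8-(2-pentyl-1,3-dioxolan-2-yl)octanoate
Product: 13 (3R)-3-[(tert-butyldimethylsilyl)oxy]-N-methoxy-N-methyl-8-(2-pentyl-1,3-dioxolan-2-yl)octanamide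
Conditions: MeNHOMe·HCl, iPrMgCl, THF, −20 → 0 °C; aq. NH4Cl
Reagents that add atoms: N,O-dimethylhydroxylamine hydrochloride, CNOC.Cl
Why: Weinreb amide formation by aminolysis of the ester with the chloromagnesium amide, run cold to avoid β-elimination of the silyloxy group, with the dioxolane shielding the ketone from the Grignard reagent.

Step 8
Reactants: 14 2,2,6-trimethyl-4H-1,3-dioxin-4-one; 15 acetyl chloride
Product: 17 2,2-dimethyl-6-(2-oxopropyl)-4H-1,3-dioxin-4-one, via lithium dienolate 16 (not isolated)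
Conditions: 14 (2 equiv), LiN(SiMe3)2 (2 equiv), THF, −78 °C; then AcCl (1 equiv), −78 °C; aq. NH4Cl
Reagents that add atoms: none
Why: Vinylogous Claisen acylation, in which the γ-deprotonated dioxinone is acylated at its γ-carbon and a second equivalent of dienolate serves as base for the more acidic product.

Step 9
Reactants: 17 2,2-dimethyl-6-(2-oxopropyl)-4H-1,3-dioxin-4-one; 13 (3R)-3-[(tert-butyldimethylsilyl)oxy]-N-methoxy-N-methyl-8-(2-pentyl-1,3-dioxolan-2-yl)octanamide
Product: 19 6-[(6R)-6-[(tert-butyldimethylsilyl)oxy]-2,4-dioxo-11-(2-pentyl-1,3-dioxolan-2-yl)undecyl]-2,2-dimethyl-4H-1,3-dioxin-4-one, via dilithium dianion 18 (not isolated)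
Conditions: 17 (2.2 equiv), LiN(iPr)2 (4.4 equiv), THF, −78 °C; then 13, −78 → −40 °C; AcOH, −78 °C
Reagents that add atoms: none
Why: Claisen-type C-acylation of a 1,3-dicarbonyl dianion by a Weinreb amide, in which the more reactive terminal carbanion (C5) forms the C4a–C5 bond and collapse to the ketone is delayed until the acidic quench, so the amide is attacked only once.

Step 10
Reactants: 19 6-[(6R)-6-[(tert-butyldimethylsilyl)oxy]-2,4-dioxo-11-(2-pentyl-1,3-dioxolan-2-yl)undecyl]-2,2-dimethyl-4H-1,3-dioxin-4-one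
Product: 21 5-[(2R)-2-[(tert-butyldimethylsilyl)oxy]-7-(2-pentyl-1,3-dioxolan-2-yl)heptyl]-7-hydroxy-2,2-dimethyl-4H-1,3-benzodioxin-4-one, via aldol carbinol 20 (not isolated)
Conditions: Et3N (3 equiv), CH2Cl2, rt
Reagents that add atoms: none
Why: Et3N deprotonates C7 to give a dienolate that runs through the dioxinone (O=C1–C8a=C8–C7), and its α-carbon C8a adds to the C4a ketone in an intramolecular aldol reaction to give carbinol 20, which loses water and enolises at C6 to the phenol, the aromatisation making the sequence irreversible. The closest known reaction type is the amine- or carbonate-mediated cycloaromatisation of 6-(2,4-dioxoalkyl)dioxinones to 7-hydroxy-1,3-benzodioxin-4-ones, a laboratory version of the polyketide aldol that leads to orsellinic acid. Ring A closes in a 6-(enolexo)-exo-trig mode through the new C8a–C4a bond. No lasting stereocentre is formed, since the carbinol carbon of 20 becomes aromatic C4a, and C3 keeps its configuration because it bears no acidic hydrogen. The selectivity needed is C8a-to-C4a closure over Claisen closure of C5 onto C1 and over lactonisation of the C6 enol oxygen onto C1, and the dioxinone secures it because its ring double bond holds C1 anti to the C7 arm, so C1 cannot be reached. A weak amine base at room temperature is chosen so that E1cB loss of the C3 silyloxy group (β to the C4a ketone) and oxygen cyclisation onto C8 should not compete.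

Step 11
Reactants: 21 5-[(2R)-2-[(tert-butyldimethylsilyl)oxy]-7-(2-pentyl-1,3-dioxolan-2-yl)heptyl]-7-hydroxy-2,2-dimethyl-4H-1,3-benzodioxin-4-one
Product: 22 5-[(2R)-2-[(tert-butyldimethylsilyl)oxy]-7-(2-pentyl-1,3-dioxolan-2-yl)heptyl]-7-methoxy-2,2-dimethyl-4H-1,3-benzodioxin-4-one
Conditions: MeI, K2CO3, acetone, rt
Reagents that add atoms: iodomethane, CI
Why: Williamson O-methylation of the only free hydroxyl (the C6 phenol), since O8 is held in the dioxinone and the C3 oxygen is silylated.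

Step 12
Reactants: 22 5-[(2R)-2-[(tert-butyldimethylsilyl)oxy]-7-(2-pentyl-1,3-dioxolan-2-yl)heptyl]-7-methoxy-2,2-dimethyl-4H-1,3-benzodioxin-4-one
Product: 24 (3R)-8-hydroxy-6-methoxy-3-[5-(2-pentyl-1,3-dioxolan-2-yl)pentyl]-3,4-dihydro-1H-isochromen-1-one, via free alcohol 23 (not isolated)
Conditions: Bu4NF (1.5 equiv), THF, 0 °C → rt; then AcOH
Reagents that add atoms: none
Why: Fluoride desilylation followed by alkoxide transacylation of a benzodioxinone, in which the C3 alkoxide attacks C1 in a 6-exo-trig closure of ring B, acetone is expelled to free the C8 phenol, and C3 is retained because its C–O bond is never broken.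

Step 13
Reactants: 24 (3R)-8-hydroxy-6-methoxy-3-[5-(2-pentyl-1,3-dioxolan-2-yl)pentyl]-3,4-dihydro-1H-isochromen-1-one
Product: 25 (3R)-8-hydroxy-6-methoxy-3-(6-oxoundecyl)-3,4-dihydro-1H-isochromen-1-one
Conditions: 2 M aq. HCl–THF (1:4), rt
Reagents that add atoms: water, O
Why: Acid-catalysed hydrolysis of the dioxolane, under which the hydrogen-bonded phenolic lactone, the aryl methyl ether and the non-epimerisable C3 centre should be stable.

**Compound list**

1 | 4-(cyclohex-1-en-1-yl)morpholine | C1CCC(=CC1)N2CCOCC2 | starting material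
2 | hexanoyl chloride | CCCCCC(=O)Cl | starting material
3 | 1-[2-(morpholin-4-yl)cyclohex-1-en-1-yl]hexan-1-one | CCCCCC(=O)C1=C(CCCC1)N2CCOCC2 | intermediate
4 | 2-hexanoylcyclohexan-1-one (racemic, enolisable centre) | CCCCCC(=O)C1CCCCC1=O | intermediate
5 | sodium 7-oxododecanoate | [Na+].CCCCCC(=O)CCCCCC([O-])=O | intermediate
6 | 7-oxododecanoic acid | CCCCCC(=O)CCCCCC(O)=O | intermediate
7 | magnesium bis(3-ethoxy-3-oxopropanoate) | [Mg+2].CCOC(=O)CC([O-])=O.CCOC(=O)CC([O-])=O | starting material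
8 | 1-(1H-imidazol-1-yl)dodecane-1,7-dione | CCCCCC(=O)CCCCCC(=O)n1ccnc1 | intermediate
9 | ethyl 3,9-dioxotetradecanoate | CCCCCC(=O)CCCCCC(=O)CC(=O)OCC | intermediate
10 | ethyl (3R)-3-hydroxy-9-oxotetradecanoate | CCCCCC(=O)CCCCC[C@@H](O)CC(=O)OCC | intermediate
11 | ethyl (3R)-3-[(tert-butyldimethylsilyl)oxy]-9-oxotetradecanoate | CCCCCC(=O)CCCCC[C@@H](O[Si](C)(C)C(C)(C)C)CC(=O)OCC | intermediate
12 | ethyl (3R)-3-[(tert-butyldimethylsilyl)oxy]-8-(2-pentyl-1,3-dioxolan-2-yl)octanoate | CCCCCC1(OCCO1)CCCCC[C@@H](O[Si](C)(C)C(C)(C)C)CC(=O)OCC | intermediate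
13 | (3R)-3-[(tert-butyldimethylsilyl)oxy]-N-methoxy-N-methyl-8-(2-pentyl-1,3-dioxolan-2-yl)octanamide | CCCCCC1(OCCO1)CCCCC[C@@H](O[Si](C)(C)C(C)(C)C)CC(=O)N(C)OC | intermediate
14 | 2,2,6-trimethyl-4H-1,3-dioxin-4-one | CC1=CC(=O)OC(C)(C)O1 | starting material
15 | acetyl chloride | CC(=O)Cl | starting material
16 | lithium dienolate of 14 (lithium 2,2-dimethyl-6-methylidene-6H-1,3-dioxin-4-olate) | [Li+].C=C1C=C([O-])OC(C)(C)O1 | intermediate
17 | 2,2-dimethyl-6-(2-oxopropyl)-4H-1,3-dioxin-4-one | CC(=O)CC1=CC(=O)OC(C)(C)O1 | intermediate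
18 | dilithium dianion of 17 (deprotonated at C7 and C5) | [Li+].[Li+].C=C([O-])C=C1C=C([O-])OC(C)(C)O1 | intermediate
19 | 6-[(6R)-6-[(tert-butyldimethylsilyl)oxy]-2,4-dioxo-11-(2-pentyl-1,3-dioxolan-2-yl)undecyl]-2,2-dimethyl-4H-1,3-dioxin-4-one | CCCCCC1(OCCO1)CCCCC[C@@H](O[Si](C)(C)C(C)(C)C)CC(=O)CC(=O)CC2=CC(=O)OC(C)(C)O2 | intermediate
20 | 5-[(2R)-2-[(tert-butyldimethylsilyl)oxy]-7-(2-pentyl-1,3-dioxolan-2-yl)heptyl]-5-hydroxy-2,2-dimethyl-5,6-dihydro-4H-1,3-benzodioxine-4,7(8H)-dione (either carbinol epimer) | CCCCCC1(OCCO1)CCCCC[C@@H](O[Si](C)(C)C(C)(C)C)CC2(O)CC(=O)CC3=C2C(=O)OC(C)(C)O3 | intermediate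
21 | 5-[(2R)-2-[(tert-butyldimethylsilyl)oxy]-7-(2-pentyl-1,3-dioxolan-2-yl)heptyl]-7-hydroxy-2,2-dimethyl-4H-1,3-benzodioxin-4-one | CCCCCC1(OCCO1)CCCCC[C@@H](O[Si](C)(C)C(C)(C)C)Cc2cc(O)cc3OC(C)(C)OC(=O)c23 | intermediate
22 | 5-[(2R)-2-[(tert-butyldimethylsilyl)oxy]-7-(2-pentyl-1,3-dioxolan-2-yl)heptyl]-7-methoxy-2,2-dimethyl-4H-1,3-benzodioxin-4-one | CCCCCC1(OCCO1)CCCCC[C@@H](O[Si](C)(C)C(C)(C)C)Cc2cc(OC)cc3OC(C)(C)OC(=O)c23 | intermediate
23 | 5-[(2R)-2-hydroxy-7-(2-pentyl-1,3-dioxolan-2-yl)heptyl]-7-methoxy-2,2-dimethyl-4H-1,3-benzodioxin-4-one | CCCCCC1(OCCO1)CCCCC[C@@H](O)Cc2cc(OC)cc3OC(C)(C)OC(=O)c23 | intermediate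
24 | (3R)-8-hydroxy-6-methoxy-3-[5-(2-pentyl-1,3-dioxolan-2-yl)pentyl]-3,4-dihydro-1H-isochromen-1-one | CCCCCC1(OCCO1)CCCCC[C@@H]2Cc3cc(OC)cc(O)c3C(=O)O2 | intermediate
25 | (3R)-8-hydroxy-6-methoxy-3-(6-oxoundecyl)-3,4-dihydro-1H-isochromen-1-one | CCCCCC(=O)CCCCC[C@@H]1Cc2cc(OC)cc(O)c2C(=O)O1 | target

**Step count and risks**

Total steps: 13. Longest linear sequence: 12 (steps 1–7, then 9–13); step 8 is a one-step branch.

Steps most likely to fail:

Step 9. Proton transfer from the amide α-carbon to the strongly basic dianion may outrun addition and lead to loss of the β-silyloxy group, or the acylation may stall. The fallback forms the same C4a–C5 bond by aldol addition and corrects the oxidation level afterwards. It sets out from ester 12 (with 17) and comes back at 19. iBu2AlH in CH2Cl2 at −78 °C should reduce 12 to (3R)-3-[(tert-butyldimethylsilyl)oxy]-8-(2-pentyl-1,3-dioxolan-2-yl)octanal F1. Addition of this aldehyde to dianion 18 at −78 °C should give 6-[(6R)-6-[(tert-butyldimethylsilyl)oxy]-4-hydroxy-2-oxo-11-(2-pentyl-1,3-dioxolan-2-yl)undecyl]-2,2-dimethyl-4H-1,3-dioxin-4-one F2 as a mixture of carbinol epimers. Oxidation with Dess–Martin periodinane (NaHCO3, CH2Cl2) should then deliver 19.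

Step 10. The cross-conjugated dioxinone dienolate is a weak carbon nucleophile, so aldol closure may be slow enough for elimination of the C3 silyloxy group or oxygen cyclisation to take over. The fallback keeps the C8a–C4a aldol bond but unmasks C1 as an ester first. It sets out from 19 and comes back at 24.
- Heating 19 in toluene–MeOH (110 °C, sealed vessel) should open the dioxinone by loss of acetone to an acylketene, which MeOH traps as methyl (9R)-9-[(tert-butyldimethylsilyl)oxy]-3,5,7-trioxo-14-(2-pentyl-1,3-dioxolan-2-yl)tetradecanoate F3.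
- K2CO3 in MeOH at rt should aromatise it through the more nucleophilic β-keto ester enolate to methyl 2-[(2R)-2-[(tert-butyldimethylsilyl)oxy]-7-(2-pentyl-1,3-dioxolan-2-yl)heptyl]-4,6-dihydroxybenzoate F4.
- MeI (1 equiv) and K2CO3 in acetone should methylate only the para hydroxyl, the ortho one being hydrogen-bonded to the ester, to give methyl 2-[(2R)-2-[(tert-butyldimethylsilyl)oxy]-7-(2-pentyl-1,3-dioxolan-2-yl)heptyl]-6-hydroxy-4-methoxybenzoate F5.
- Bu4NF in THF should give methyl 2-hydroxy-6-[(2R)-2-hydroxy-7-(2-pentyl-1,3-dioxolan-2-yl)heptyl]-4-methoxybenzoate F6 (not isolated), whose alkoxide lactonises onto the methyl ester to give 24.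

Step 12. Water in the fluoride reagent may protonate the alkoxide before it acylates, and hydroxide may open the dioxinone hydrolytically, so ring B may not close cleanly. The fallback separates the events and closes ring B under acid. It sets out from 22 and comes back at 25, so it also replaces step 13. KOH in THF–MeOH–H2O at 60 °C should hydrolyse the benzodioxinone with loss of acetone to 2-[(2R)-2-[(tert-butyldimethylsilyl)oxy]-7-(2-pentyl-1,3-dioxolan-2-yl)heptyl]-6-hydroxy-4-methoxybenzoic acid F7. Treatment with 3 M aq. HCl–THF at 40 °C should remove the silyl group and the dioxolane to give 2-hydroxy-6-[(2R)-2-hydroxy-8-oxotridecyl]-4-methoxybenzoic acid F8 (not isolated). This hydroxy acid should lactonise under the same acid to 25 with retention at C3, since only the acyl–oxygen bond is formed.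

**Further compounds**

F1 | step 9 | (3R)-3-[(tert-butyldimethylsilyl)oxy]-8-(2-pentyl-1,3-dioxolan-2-yl)octanal | CCCCCC1(OCCO1)CCCCC[C@@H](O[Si](C)(C)C(C)(C)C)CC=O
F2 | step 9 | 6-[(6R)-6-[(tert-butyldimethylsilyl)oxy]-4-hydroxy-2-oxo-11-(2-pentyl-1,3-dioxolan-2-yl)undecyl]-2,2-dimethyl-4H-1,3-dioxin-4-one | CCCCCC1(OCCO1)CCCCC[C@@H](O[Si](C)(C)C(C)(C)C)CC(O)CC(=O)CC2=CC(=O)OC(C)(C)O2
F3 | step 10 | methyl (9R)-9-[(tert-butyldimethylsilyl)oxy]-3,5,7-trioxo-14-(2-pentyl-1,3-dioxolan-2-yl)tetradecanoate | CCCCCC1(OCCO1)CCCCC[C@@H](O[Si](C)(C)C(C)(C)C)CC(=O)CC(=O)CC(=O)CC(=O)OC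
F4 | step 10 | methyl 2-[(2R)-2-[(tert-butyldimethylsilyl)oxy]-7-(2-pentyl-1,3-dioxolan-2-yl)heptyl]-4,6-dihydroxybenzoate | CCCCCC1(OCCO1)CCCCC[C@@H](O[Si](C)(C)C(C)(C)C)Cc2cc(O)cc(O)c2C(=O)OC
F5 | step 10 | methyl 2-[(2R)-2-[(tert-butyldimethylsilyl)oxy]-7-(2-pentyl-1,3-dioxolan-2-yl)heptyl]-6-hydroxy-4-methoxybenzoate | CCCCCC1(OCCO1)CCCCC[C@@H](O[Si](C)(C)C(C)(C)C)Cc2cc(OC)cc(O)c2C(=O)OC
F6 | step 10 | methyl 2-hydroxy-6-[(2R)-2-hydroxy-7-(2-pentyl-1,3-dioxolan-2-yl)heptyl]-4-methoxybenzoate | CCCCCC1(OCCO1)CCCCC[C@@H](O)Cc2cc(OC)cc(O)c2C(=O)OC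
F7 | step 12 | 2-[(2R)-2-[(tert-butyldimethylsilyl)oxy]-7-(2-pentyl-1,3-dioxolan-2-yl)heptyl]-6-hydroxy-4-methoxybenzoic acid | CCCCCC1(OCCO1)CCCCC[C@@H](O[Si](C)(C)C(C)(C)C)Cc2cc(OC)cc(O)c2C(=O)O
F8 | step 12 | 2-hydroxy-6-[(2R)-2-hydroxy-8-oxotridecyl]-4-methoxybenzoic acid | CCCCCC(=O)CCCCC[C@@H](O)Cc1cc(OC)cc(O)c1C(=O)O
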